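Readings and results stem from a simulated flask with made-up constants; noise was put on by code.

The south-east run was my starting point for the west flask, and I read it as a rate. Between its first two readings target came at 0.153 M min⁻¹, between 0.78 min and 1.3 min at 0.254 M min⁻¹, and over its last two readings at 0.0442 M min⁻¹, so the south-east rate climbed and then fell by a factor of 5.75.

in all of them: partner 2.00 M

| charge | starting material | time |
|---|---|---|
| south-east | 0.800 M |  |
| north | 1.20 M |  |
| west | 2.00 M | 6.7 min |

- south-east run (time / min: [target] / M): 0.27: 0.0118; 0.46: 0.0409; 0.78: 0.1126; 1.3: 0.2446; 2.3: 0.4055; 3.9: 0.5298; 6.7: 0.6536
- north run (time / min: [target] / M): 0.27: 0.0188; 0.46: 0.0829; 0.78: 0.2417; 1.3: 0.4873; 2.3: 0.7018; 3.9: 0.8639; 6.7: 1.0150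

(standard deviation of a reading: 0.002 M)

* apparent order in [starting material] of the starting rate, round the charge of the south-east run (the rate where two percent of its starting material have turned into target) (one fixed amount of target, the same in the runs compared)
* target in the west run at 6.7 min, as a share of the starting material charged

- Overall: starting material + partner -> target.
- Constant volume, constant temperature.
- "The second partner" is partner.
- An order is taken over about fifteen percent of the charge, up and down.

For the end of a run I called the gap the share of the charged starting material that has not yet appeared as c(target), and I took the tail time, the time in which the gap shrinks by a factor of e between the last two readings, as a first-order lag 4.57 min in the south-east run. The north run, with 1.50 times the charge, gave 4.69 min, so I carried the tail time over to the west flask.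

The tail needs a point to start from. At 1.3 min the north run had reached 40.6 % of its charge against 30.6 % in the south-east run, which favours a larger charge, but the west flask holds 1.00 partner per starting material against 2.50 in the south-east run. I judged that these roughly cancel and gave the west flask the south-east gap of a half at 2.3 min, which after the tail makes 80.9 % target at 6.7 min.

The forecast said 81 % and an order of 0.75, on the grounds that “The curves start with a clear lag”.

The west flask gave 79.2 %, and the order came out at 0.88, from these steps:

    starting material + partner → intermediate (0.6600 M⁻¹ min⁻¹)
    intermediate → target (0.2172 min⁻¹)
    partner → lost reagent (0.1650 min⁻¹)
    starting material + partner + target → 2 target (4.266 M⁻² min⁻¹)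

The west gap at 6.7 min was 20.8 %, larger than the 19.1 % of my reckoning. The north run stood at half of its charge at 1.72 min, and the same tail time carries that to a gap of 16.8 % at 6.7 min, where the north reading left 15.4 %.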